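**Plan**

- The retrosynthesis first cuts the bond between the bridging CH2 and the only ring CH carbon of ring B (the dimethylated dienone), giving a ring A quinone methide and acetylfilicinic acid; the latter goes back to 2',4',6'-trihydroxyacetophenone by removing the two methyl C–C bonds.
- Ring A is then cut at three C–C bonds (phenol numbering C1–C2, C1–C6 and C3–C4) into a 3-methoxy-2-(silyloxymethyl)cyclobutenone and a siloxyalkyne that carries the acetyl group as a dioxolane.
- Forward: the siloxyalkyne (two steps from ethyl pyruvate) and the cyclobutenone (four steps from trichloroethylene) are fused to ring A, and the ketal is opened. Ring B, made separately in one step, is attached last through the benzylic carbon that the cyclobutenone already carried.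
- The target has no stereocentre. The only stereogenic carbon on the way, the quaternary carbon of the transient cyclobutenone adduct, becomes an aromatic carbon.

Key step: step 7

Assumption: ring B is a β-triketone that equilibrates between enol tautomers; it is written throughout in the tautomer of the target SMILES.

**Route**

Step 1
Reactants: 1 ethyl pyruvate (ethyl 2-oxopropanoate)
Product: 2 ethyl 2-methyl-1,3-dioxolane-2-carboxylate
Conditions: HOCH2CH2OH, p-TsOH (cat.), toluene, Dean–Stark, reflux
Reagents that add atoms: ethylene glycol, OCCO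
Why: Acid-catalysed ketalisation of the activated ketone of an α-keto ester, driven by azeotropic removal of water, masks the future acetyl group and leaves the ester free for homologation.

Step 2
Reactants: 2 ethyl 2-methyl-1,3-dioxolane-2-carboxylate
Product: 4 triisopropyl{[(2-methyl-1,3-dioxolan-2-yl)ethynyl]oxy}silane, via lithium ynolate 3 (not isolated)
Conditions: CH2Br2, lithium 2,2,6,6-tetramethylpiperidide (LiTMP), THF, −78 °C; then 2; n-BuLi, −78 °C → rt; TIPSCl, −78 → 0 °C
Reagents that add atoms: dibromomethane, BrCBr; chlorotri(propan-2-yl)silane (TIPSCl), CC(C)[Si](Cl)(C(C)C)C(C)C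
Why: Kowalski ester homologation: dibromomethyllithium adds to the ester and, after bromine–lithium exchange, 1,2-shift of the dioxolanyl carbon gives lithium ynolate 3, which the bulky silyl chloride traps on oxygen.

Step 3
Reactants: 5 trichloroethylene
Product: 7 (E)-1,2-dichloro-1-methoxyethene, via dichloroacetylene 6 (not isolated)
Conditions: MeOH, KH, THF, 0 °C; then 5, −50 °C → rt
Reagents that add atoms: methanol, CO
Why: Methoxide dehydrochlorinates trichloroethylene to dichloroacetylene 6, to which methanol adds in anti fashion (base-mediated elimination–addition), the standard entry to dichlorovinyl ethers as alkoxyalkyne precursors.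

Step 4
Reactants: 7 (E)-1,2-dichloro-1-methoxyethene
Product: 11 tert-butyl[(3-methoxyprop-2-yn-1-yl)oxy]dimethylsilane, via 1-chloro-2-methoxyethyne 8 (not isolated), via lithium methoxyacetylide 9 (not isolated), via lithium 3-methoxyprop-2-yn-1-olate 10 (not isolated)
Conditions: n-BuLi (2.2 equiv), THF, −78 → −40 °C; (CH2O)n, −40 °C → rt; TBSCl, imidazole (cat.), DMF, 0 °C → rt
Reagents that add atoms: formaldehyde (as paraformaldehyde), C=O; tert-butyl(chloro)dimethylsilane (TBSCl), CC(C)(C)[Si](C)(C)Cl
Why: Dehydrochlorination to chloroalkyne 8 and chlorine–lithium exchange give acetylide 9, whose 1,2-addition to formaldehyde and in situ O-silylation of alkoxide 10 deliver the protected ynol ether without exposing the acid-sensitive free alcohol.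

Step 5
Reactants: 11 tert-butyl[(3-methoxyprop-2-yn-1-yl)oxy]dimethylsilane
Product: 12 2-({[tert-butyl(dimethyl)silyl]oxy}methyl)-4,4-dichloro-3-methoxycyclobut-2-en-1-one
Conditions: Cl3CCOCl, Zn(Cu), Et2O–DME, rt
Reagents that add atoms: trichloroacetyl chloride, ClC(=O)C(Cl)(Cl)Cl
Why: [2+2] cycloaddition of dichloroketene, made in the flask from the acid chloride and zinc, with the electron-rich ynol ether, whose carbon remote from the methoxy group bonds to the ketene carbonyl carbon and so fixes the 3-methoxy-2-alkyl pattern, while DME ties up ZnCl2.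

Step 6
Reactants: 12 2-({[tert-butyl(dimethyl)silyl]oxy}methyl)-4,4-dichloro-3-methoxycyclobut-2-en-1-one
Product: 13 2-({[tert-butyl(dimethyl)silyl]oxy}methyl)-3-methoxycyclobut-2-en-1-one
Conditions: Zn dust, AcOH, TMEDA, MeOH, 0 °C → rt
Reagents that add atoms: none
Why: Zinc-mediated reductive dechlorination of the α,α-dichloro ketone in buffered acetic acid is the standard way from dichloroketene adducts to 4-unsubstituted cyclobutenones; the silyl ether is a poor leaving group and methanol matches the enol ether.

Step 7
Reactants: 13 2-({[tert-butyl(dimethyl)silyl]oxy}methyl)-3-methoxycyclobut-2-en-1-one; 4 triisopropyl{[(2-methyl-1,3-dioxolan-2-yl)ethynyl]oxy}silane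
Product: 18 4-({[tert-butyl(dimethyl)silyl]oxy}methyl)-5-methoxy-2-(2-methyl-1,3-dioxolan-2-yl)-3-{[tri(propan-2-yl)silyl]oxy}phenol, via vinylketene 14 (not isolated), via 4-vinylcyclobutenone 15 (not isolated), via dienylketene 16 (not isolated), via cyclohexa-2,4-dienone 17 (not isolated)
Conditions: 4 (1.3 equiv), toluene, 80 → 110 °C, argon
Reagents that add atoms: none
Why: On heating, 13 opens reversibly (4π) to vinylketene 14, whose electrophilic ketene carbon is attacked by the nucleophilic, ketal-bearing carbon of siloxyalkyne 4 in a [2+2] cycloaddition to give 4-vinylcyclobutenone 15. A second 4π opening gives dienylketene 16, and ring A is closed by thermal disrotatory 6π electrocyclisation between the ketene carbon and the terminal methylene carbon, after which dienone 17 tautomerises to phenol 18. This is the Danheiser benzannulation of a cyclobutenone with a siloxyalkyne, the known route to resorcinol monosilyl ethers. No stereocentre remains, since the quaternary carbon of 15 becomes an aromatic carbon. The step needs one regiochemistry in the [2+2] event, and the polarity of the silyl ynol ether (carbon remote from oxygen nucleophilic) against the ketene (carbonyl carbon electrophilic) secures it, placing the masked acetyl group between the new hydroxyl and the silyl ether and the silyloxymethyl carbon between the silyl ether and the methyl ether. A small excess of 4 keeps the phenolic product from being acylated by unreacted ketene, and the silyl ethers and the ketal are inert to neutral heating.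

Step 8
Reactants: 18 4-({[tert-butyl(dimethyl)silyl]oxy}methyl)-5-methoxy-2-(2-methyl-1,3-dioxolan-2-yl)-3-{[tri(propan-2-yl)silyl]oxy}phenol
Product: 19 1-[3-({[tert-butyl(dimethyl)silyl]oxy}methyl)-6-hydroxy-4-methoxy-2-{[tri(propan-2-yl)silyl]oxy}phenyl]ethan-1-one
Conditions: PPTS (cat.), acetone–H2O, rt
Reagents that add atoms: water, O
Why: Acid-catalysed hydrolysis of the dioxolane, fast because the oxocarbenium ion is stabilised by the electron-rich arene, frees the hydrogen-bonded acetyl group under conditions that spare both silyl ethers and lowers the nucleophilicity of ring A before the coupling.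

Step 9
Reactants: 20 2',4',6'-trihydroxyacetophenone (1-(2,4,6-trihydroxyphenyl)ethan-1-one)
Product: 22 acetylfilicinic acid (2-acetyl-3,5-dihydroxy-4,4-dimethylcyclohexa-2,5-dien-1-one), via 3-methylphloroacetophenone 21 (not isolated)
Conditions: NaOMe, MeI, MeOH, 0 °C → rt
Reagents that add atoms: iodomethane, CI
Why: Dearomatising geminal C-methylation of the phloroacetophenone polyanion (alkylation of a phenolate at carbon), the classical entry to acylfilicinic acids, passes through mono-C-methyl compound 21 and blocks one ring carbon as CMe2.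

Step 10
Reactants: 19 1-[3-({[tert-butyl(dimethyl)silyl]oxy}methyl)-6-hydroxy-4-methoxy-2-{[tri(propan-2-yl)silyl]oxy}phenyl]ethan-1-one; 22 acetylfilicinic acid
Product: 25 2-acetyl-6-[(3-acetyl-2,4-dihydroxy-6-methoxyphenyl)methyl]-3,5-dihydroxy-4,4-dimethylcyclohexa-2,5-dien-1-one (CNP0224819.0), via hydroxymethyl acetophenone 23 (not isolated), via quinone methide 24 (not isolated)
Conditions: 22 (3 equiv), TBAF, THF, 0 °C → rt; then 1 M HCl
Reagents that add atoms: none
Why: Fluoride cleaves both silyl ethers, the resulting hydroxymethyl phenolate 23 loses hydroxide to quinone methide 24 as in the formaldehyde-mediated methylene bridging of acylphloroglucinols, and Michael addition of the enolate of 22 through its only ring CH gives the target after acidification.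

**Compound list**

1 | ethyl pyruvate (ethyl 2-oxopropanoate) | CCOC(=O)C(C)=O | starting material
2 | ethyl 2-methyl-1,3-dioxolane-2-carboxylate | CCOC(=O)C1(C)OCCO1 | intermediate
3 | lithium 2-(2-methyl-1,3-dioxolan-2-yl)ethyn-1-olate (lithium ynolate, formed in the flask) | [Li+].[O-]C#CC1(C)OCCO1 | intermediate
4 | triisopropyl{[(2-methyl-1,3-dioxolan-2-yl)ethynyl]oxy}silane | CC1(C#CO[Si](C(C)C)(C(C)C)C(C)C)OCCO1 | intermediate
5 | trichloroethylene | ClC=C(Cl)Cl | starting material
6 | dichloroacetylene (formed in the flask) | ClC#CCl | intermediate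
7 | (E)-1,2-dichloro-1-methoxyethene | CO/C(Cl)=C\Cl | intermediate
8 | 1-chloro-2-methoxyethyne (formed in the flask) | COC#CCl | intermediate
9 | lithium methoxyacetylide (formed in the flask) | [Li]C#COC | intermediate
10 | lithium 3-methoxyprop-2-yn-1-olate (formed in the flask) | [Li+].[O-]CC#COC | intermediate
11 | tert-butyl[(3-methoxyprop-2-yn-1-yl)oxy]dimethylsilane | COC#CCO[Si](C)(C)C(C)(C)C | intermediate
12 | 2-({[tert-butyl(dimethyl)silyl]oxy}methyl)-4,4-dichloro-3-methoxycyclobut-2-en-1-one | COC1=C(CO[Si](C)(C)C(C)(C)C)C(=O)C1(Cl)Cl | intermediate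
13 | 2-({[tert-butyl(dimethyl)silyl]oxy}methyl)-3-methoxycyclobut-2-en-1-one | COC1=C(CO[Si](C)(C)C(C)(C)C)C(=O)C1 | intermediate
14 | 2-({[tert-butyl(dimethyl)silyl]oxy}methyl)-3-methoxybuta-1,3-dien-1-one (vinylketene, formed in the flask) | C=C(OC)C(CO[Si](C)(C)C(C)(C)C)=C=O | intermediate
15 | 4-({[tert-butyl(dimethyl)silyl]oxy}methyl)-4-(1-methoxyethenyl)-2-(2-methyl-1,3-dioxolan-2-yl)-3-{[tri(propan-2-yl)silyl]oxy}cyclobut-2-en-1-one (racemic, formed in the flask) | O=C1C(C2(C)OCCO2)=C(O[Si](C(C)C)(C(C)C)C(C)C)C1(CO[Si](C)(C)C(C)(C)C)C(OC)=C | intermediate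
16 | (3E)-4-({[tert-butyl(dimethyl)silyl]oxy}methyl)-5-methoxy-2-(2-methyl-1,3-dioxolan-2-yl)-3-{[tri(propan-2-yl)silyl]oxy}hexa-1,3,5-trien-1-one (dienylketene, formed in the flask) | O=C=C(C1(C)OCCO1)/C(O[Si](C(C)C)(C(C)C)C(C)C)=C(CO[Si](C)(C)C(C)(C)C)\C(OC)=C | intermediate
17 | 4-({[tert-butyl(dimethyl)silyl]oxy}methyl)-5-methoxy-2-(2-methyl-1,3-dioxolan-2-yl)-3-{[tri(propan-2-yl)silyl]oxy}cyclohexa-2,4-dien-1-one (formed in the flask) | O=C1CC(OC)=C(CO[Si](C)(C)C(C)(C)C)C(O[Si](C(C)C)(C(C)C)C(C)C)=C1C1(C)OCCO1 | intermediate
18 | 4-({[tert-butyl(dimethyl)silyl]oxy}methyl)-5-methoxy-2-(2-methyl-1,3-dioxolan-2-yl)-3-{[tri(propan-2-yl)silyl]oxy}phenol | COc1cc(O)c(C2(C)OCCO2)c(O[Si](C(C)C)(C(C)C)C(C)C)c1CO[Si](C)(C)C(C)(C)C | intermediate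
19 | 1-[3-({[tert-butyl(dimethyl)silyl]oxy}methyl)-6-hydroxy-4-methoxy-2-{[tri(propan-2-yl)silyl]oxy}phenyl]ethan-1-one | COc1cc(O)c(C(C)=O)c(O[Si](C(C)C)(C(C)C)C(C)C)c1CO[Si](C)(C)C(C)(C)C | intermediate
20 | 2',4',6'-trihydroxyacetophenone (1-(2,4,6-trihydroxyphenyl)ethan-1-one) | CC(=O)c1c(O)cc(O)cc1O | starting material
21 | 1-(2,4,6-trihydroxy-3-methylphenyl)ethan-1-one (3-methylphloroacetophenone, formed in the flask) | CC(=O)c1c(O)cc(O)c(C)c1O | intermediate
22 | acetylfilicinic acid (2-acetyl-3,5-dihydroxy-4,4-dimethylcyclohexa-2,5-dien-1-one) | CC(=O)C1=C(O)C(C)(C)C(O)=CC1=O | intermediate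
23 | 1-[2,6-dihydroxy-3-(hydroxymethyl)-4-methoxyphenyl]ethan-1-one (formed in the flask) | COc1cc(O)c(C(C)=O)c(O)c1CO | intermediate
24 | 2-acetyl-3-hydroxy-5-methoxy-6-methylidenecyclohexa-2,4-dien-1-one (quinone methide, formed in the flask) | C=C1C(OC)=CC(O)=C(C(C)=O)C1=O | intermediate
25 | 2-acetyl-6-[(3-acetyl-2,4-dihydroxy-6-methoxyphenyl)methyl]-3,5-dihydroxy-4,4-dimethylcyclohexa-2,5-dien-1-one (CNP0224819.0) | COc1cc(O)c(C(C)=O)c(O)c1CC1=C(O)C(C)(C)C(O)=C(C(C)=O)C1=O | target

**Step count**

Total step count: 10.
Longest linear sequence: 7 steps (steps 3, 4, 5, 6, 7, 8 and 10, from trichloroethylene).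

**Steps most likely to fail**

Step 7. The vinylketene 14 may be intercepted by the phenol of product 18 (aryl ester formation) or may oligomerise, and the [2+2] addition at the alkyne carbon next to the quaternary ketal carbon may be slow. The fallback gives up the annulation and builds ring A from the phloroglucinol core. It sets out from 20, which should be methylated selectively at the non-chelated para hydroxyl (Me2SO4, one equivalent, K2CO3, acetone, reflux) to give 1-(2,6-dihydroxy-4-methoxyphenyl)ethan-1-one F1. F1 and 22 would then be treated with aqueous formaldehyde in dilute aqueous KOH at 0 °C → rt. Hydroxymethylation of F1 at one of its two equivalent ring CH positions should give 23 in the flask, where the fallback comes back to the route; 23 goes on through 24 to 25. Symmetrical dimers from the same reaction would have to be separated.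

Step 10. Quinone methide 24 may be captured by the free aromatic CH of a second ring A unit instead of by 22 (self-condensation). After coupling, base may reopen the methylene bridge by retro-Michael reaction and scramble the halves, and alkylation may occur on oxygen. The fallback changes the oxidation level and joins the halves by condensation and hydride transfer. It sets out from 19: the primary silyl ether should be cleaved selectively with HF·pyridine buffered with pyridine in THF at 0 °C to give 1-[6-hydroxy-3-(hydroxymethyl)-4-methoxy-2-{[tri(propan-2-yl)silyl]oxy}phenyl]ethan-1-one F2. Oxidation with MnO2 in CH2Cl2 should give 3-acetyl-4-hydroxy-6-methoxy-2-{[tri(propan-2-yl)silyl]oxy}benzaldehyde F3. Organocatalytic reductive alkylation of 22 with F3 (L-proline as catalyst, Hantzsch ester, CH2Cl2, rt) should give 2-acetyl-6-[(3-acetyl-4-hydroxy-6-methoxy-2-{[tri(propan-2-yl)silyl]oxy}phenyl)methyl]-3,5-dihydroxy-4,4-dimethylcyclohexa-2,5-dien-1-one F4. TBAF buffered with AcOH in THF should then remove the aryl silyl ether, and the fallback comes back to the route at 25.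

Step 5. ZnCl2 formed with the ketene may hydrate or oligomerise the ynol ether or strip the silyl ether, and the dichlorocyclobutenone may isomerise by 1,3-shift of chlorine before it is reduced. The fallback uses ketene itself in place of dichloroketene. It sets out from 11: ketene gas, generated by pyrolysis of acetone, would be passed into a solution of 11 in CH2Cl2 at 0 °C. The [2+2] cycloaddition, known for alkoxyalkynes, should give 13 directly with the same regiochemistry. The fallback comes back to the route at 13 and makes 12 and step 6 unnecessary.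

**Further compounds**

F1 | step 7 | 1-(2,6-dihydroxy-4-methoxyphenyl)ethan-1-one | COc1cc(O)c(C(C)=O)c(O)c1
F2 | step 10 | 1-[6-hydroxy-3-(hydroxymethyl)-4-methoxy-2-{[tri(propan-2-yl)silyl]oxy}phenyl]ethan-1-one | COc1cc(O)c(C(C)=O)c(O[Si](C(C)C)(C(C)C)C(C)C)c1CO
F3 | step 10 | 3-acetyl-4-hydroxy-6-methoxy-2-{[tri(propan-2-yl)silyl]oxy}benzaldehyde | COc1cc(O)c(C(C)=O)c(O[Si](C(C)C)(C(C)C)C(C)C)c1C=O
F4 | step 10 | 2-acetyl-6-[(3-acetyl-4-hydroxy-6-methoxy-2-{[tri(propan-2-yl)silyl]oxy}phenyl)methyl]-3,5-dihydroxy-4,4-dimethylcyclohexa-2,5-dien-1-one | COc1cc(O)c(C(C)=O)c(O[Si](C(C)C)(C(C)C)C(C)C)c1CC1=C(O)C(C)(C)C(O)=C(C(C)=O)C1=O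
F0 | step 5 | none | none
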